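**Strategy.** The route rests on opening ring B at C5–C6 (drimane numbering). C5 sits between the fully substituted C4 and C10, so a C5 ketone on ring A cannot enolise and waits as a latent electrophile. In one operation the C10 enolate of an enantioenriched 1-silyl ketone adds to di-tert-butyl fumarate (C9/C8 with C11/C12), the resulting ester enolate adds to vinyltriphenylphosphonium bromide (C7/C6), and the ylide closes ring B by intramolecular Wittig olefination at C5. Hydrogenation then sets the trans ring fusion; the silyl group directs C10 and is the masked 1β-oxygen. The precursor is a monocyclic 3-silyl-2,6,6-trimethylcyclohexanone.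

Key step: step 3

Remarks on the chemistry:
- Bicyclic compounds carry drimane numbering (ring A: C1–C5, C10; ring B: C5–C10; C11 on C9; C12 on C8); β is the face of the C10 methyl group.
- The ligand enantiomer in step 2 is chosen to be the one that gives the (3R) silane.

**Step 1**
Reactants: 1 2,2,6-trimethylcyclohexan-1-one
Product: 2 2,6,6-trimethylcyclohex-2-en-1-one
Conditions: IBX (1.5 equiv), DMSO, 75 °C
Reagents that add atoms: none
Why: IBX dehydrogenation of a ketone through its enol; C6–H is the only α-hydrogen, so only one enone regioisomer can form.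

**Step 2**
Reactants: 2 2,6,6-trimethylcyclohex-2-en-1-one
Product: 3 (2R,3R)-3-[dimethyl(phenyl)silyl]-2,6,6-trimethylcyclohexan-1-one
Conditions: PhMe2Si–Bpin (1.5 equiv), [Rh(cod)2]OTf (5 mol%), BINAP (10 mol%) of the required handedness, Et3N, 1,4-dioxane/H2O 10:1, 50 °C
Reagents that add atoms: dimethyl(phenyl)silylboronic acid pinacol ester, CC1(C)OB(OC1(C)C)[Si](C)(C)c1ccccc1
Why: Rhodium-catalysed enantioselective conjugate silyl transfer to a cyclic enone; the chiral bisphosphine complex selects the enone face and so sets the silicon-bearing carbon (future C1), while protonation should give mainly the 2,3-trans ketone (C2 is enolised again in step 3).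

**Step 3**
Reactants: 3 (2R,3R)-3-[dimethyl(phenyl)silyl]-2,6,6-trimethylcyclohexan-1-one; 4 di-tert-butyl fumarate; 5 vinyltriphenylphosphonium bromide
Product: 8 di-tert-butyl 1β-[dimethyl(phenyl)silyl]drim-5-ene-11,12-dioate as C8/C9 epimers, via ester enolate 6 (not isolated), via phosphorus ylide 7 (not isolated)
Conditions: LDA (1.05 equiv), THF, −78 → 0 °C; 4, −78 → −40 °C; 5, −40 °C → reflux
Reagents that add atoms: none
Why: LDA removes the only α-hydrogen of 3 (C10–H; C4 is quaternary) and the lithium enolate adds through C10 to 4 on the face anti to the neighbouring C1 silyl group; ester enolate 6 then adds to vinylphosphonium salt 5 to give ylide 7, whose carbanion (C6) attacks the C5 ketone, and loss of Ph3PO from the oxaphosphetane gives the C5=C6 bond. The closest known chemistry is the one-pot Michael–Michael–Wittig assembly of cyclohexenes from a ketone enolate, an acrylate-type acceptor and a vinylphosphonium salt. Ring B closes by 6-exo-trig addition of the ylide carbon to the carbonyl group, followed by cycloreversion of the four-membered oxaphosphetane. The quaternary C10 is controlled by the C1 stereocentre (anti alkylation of a β-silyl enolate, methyl ends cis to silicon); C8 and C9 form as mixtures and are corrected in steps 5 and 7. The step needs the ylide to choose the hindered C5 ketone over the ester groups; the tert-butyl esters should secure this, because the only competing ring closure is acylation at C11.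

**Step 4**
Reactants: 8 di-tert-butyl 1β-[dimethyl(phenyl)silyl]drim-5-ene-11,12-dioate
Product: 9 di-tert-butyl 1β-[dimethyl(phenyl)silyl]-5α-drimane-11,12-dioate as C8/C9 epimers
Conditions: H2 (4 atm), Pd/C, EtOAc, rt
Reagents that add atoms: none
Why: Heterogeneous hydrogenation from the α face, opposite to the axial C10 methyl and the β methyl on C4, should give the 5α-H trans-decalin.

**Step 5**
Reactants: 9 di-tert-butyl 1β-[dimethyl(phenyl)silyl]-5α-drimane-11,12-dioate
Product: 11 di-tert-butyl 1β-[dimethyl(phenyl)silyl]drim-7-ene-11,12-dioate as C9 epimers, via α-phenylselanyl diester 10 (not isolated)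
Conditions: LDA (1.3 equiv), THF, −78 → −30 °C; PhSeBr, −78 °C; then 30% H2O2, pyridine, CH2Cl2, 0 °C → rt
Reagents that add atoms: none
Why: α-Selenenylation of the less hindered ester enolate (C8) and selenoxide syn-elimination introduce the ring B unsaturation; any Δ8 isomer converges with the Δ7 ester in step 7.

**Step 6**
Reactants: 11 di-tert-butyl 1β-[dimethyl(phenyl)silyl]drim-7-ene-11,12-dioate
Product: 12 di-tert-butyl 1β-hydroxydrim-7-ene-11,12-dioate as C9 epimers
Conditions: Hg(OAc)2, AcOOH, AcOH, rt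
Reagents that add atoms: peracetic acid, CC(=O)OO
Why: Fleming–Tamao oxidation: mercuridesilylation of the phenyl group, then a peracid-induced shift of C1 from silicon to oxygen, turns C–Si into C–OH with retention and gives the 1β-alcohol; the electron-poor C7=C8 bond should not be epoxidised.

**Step 7**
Reactants: 12 di-tert-butyl 1β-hydroxydrim-7-ene-11,12-dioate
Product: 14 di-tert-butyl 1β-hydroxydrim-7-ene-11,12-dioate of natural C9 configuration (9α-H), via dilithium dienolate 13 (not isolated)
Conditions: LDA (3 equiv), THF, −78 → −30 °C; then AcOH, THF, −78 °C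
Reagents that add atoms: none
Why: Deconjugative kinetic protonation of an ester dienolate: the doubly activated C9–H (or C7–H of the Δ8 isomer) is removed and the dienolate is protonated at its α-carbon C9 from the α face, opposite to the axial C10 methyl, which sets C9 and leaves the Δ7 double bond.

**Step 8**
Reactants: 14 di-tert-butyl 1β-hydroxydrim-7-ene-11,12-dioate (9α-H)
Product: 15 drim-7-ene-1β,11,12-triol
Conditions: LiAlH4, THF, 0 °C → reflux
Reagents that add atoms: none
Why: Hydride reduction of both esters to primary alcohols; C9 is no longer epimerisable afterwards.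

**Step 9**
Reactants: 15 drim-7-ene-1β,11,12-triol
Product: 16 11,12-bis(triethylsilyloxy)drim-7-en-1β-ol
Conditions: TESCl (2.2 equiv), imidazole, CH2Cl2, −20 °C
Reagents that add atoms: chlorotriethylsilane, CC[Si](Cl)(CC)CC
Why: Silylation of the two primary hydroxyl groups; the neopentyl secondary 1β-hydroxyl is too hindered to react at low temperature.

**Step 10**
Reactants: 17 (E)-p-coumaric acid
Product: 19 (E)-3-[4-(tert-butyldimethylsilyloxy)phenyl]prop-2-enoic acid, via silyl ester 18 (not isolated)
Conditions: TBSCl (2.5 equiv), imidazole, DMF, rt; then AcOH/THF/H2O, rt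
Reagents that add atoms: tert-butyl(chloro)dimethylsilane, CC(C)(C)[Si](C)(C)Cl
Why: Silylation of phenol and acid, then selective hydrolysis of the labile silyl ester; the aryl silyl ether is stable to mild acid.

**Step 11**
Reactants: 16 11,12-bis(triethylsilyloxy)drim-7-en-1β-ol; 19 (E)-3-[4-(tert-butyldimethylsilyloxy)phenyl]prop-2-enoic acid
Product: 21 11,12-bis(triethylsilyloxy)drim-7-en-1β-yl (E)-3-[4-(tert-butyldimethylsilyloxy)phenyl]prop-2-enoate, via mixed anhydride 20 (not isolated)
Conditions: 2,4,6-trichlorobenzoyl chloride, Et3N, THF, rt; then 16, DMAP, PhMe, 80 °C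
Reagents that add atoms: none
Why: Yamaguchi esterification; the acylpyridinium ion formed from the mixed anhydride is reactive enough for the hindered secondary alcohol, and the (E)-alkene is carried over unchanged.

**Step 12**
Reactants: 21 the bis-TES coumarate ester
Product: 22 11,12-dihydroxydrim-7-en-1β-yl (E)-3-[4-(tert-butyldimethylsilyloxy)phenyl]prop-2-enoate
Conditions: PPTS, MeOH/CH2Cl2, 0 °C → rt
Reagents that add atoms: none
Why: Acid-catalysed methanolysis cleaves the primary alkyl triethylsilyl ethers, while the aryl tert-butyldimethylsilyl ether and the cinnamate are stable to mild acid.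

**Step 13**
Reactants: 22 the 11,12-diol
Product: 23 1β-[(E)-4-(tert-butyldimethylsilyloxy)cinnamoyloxy]polygodial (drim-7-ene-11,12-dial 1β-ester)
Conditions: (COCl)2, DMSO, CH2Cl2, −78 °C; Et3N, −78 → −30 °C
Reagents that add atoms: none
Why: Swern oxidation of both primary alcohols to the ene-dialdehyde; the low temperature and short contact with base should prevent epimerisation at C9, and the phenol stays protected.

**Step 14**
Reactants: 23 the silyl-protected dialdehyde
Product: 24 1β-(E)-p-coumaroyloxypolygodial (CNP0187624.1)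
Conditions: TBAF/AcOH (1:1), THF, 0 °C
Reagents that add atoms: none
Why: Fluoride cleavage of the aryl silyl ether; the acetic acid buffer should protect the base-sensitive C9 centre and the ester.

**Compound list**

1 | 2,2,6-trimethylcyclohexan-1-one | CC1CCCC(C)(C)C1=O | starting material
2 | 2,6,6-trimethylcyclohex-2-en-1-one | CC1=CCCC(C)(C)C1=O | intermediate
3 | (2R,3R)-3-[dimethyl(phenyl)silyl]-2,6,6-trimethylcyclohexan-1-one (2,3-trans) | CC1(C)CC[C@@H]([Si](C)(C)c2ccccc2)[C@H](C)C1=O | intermediate
4 | di-tert-butyl fumarate | CC(C)(C)OC(=O)/C=C/C(=O)OC(C)(C)C | starting material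
5 | vinyltriphenylphosphonium bromide | C=C[P+](c1ccccc1)(c1ccccc1)c1ccccc1.[Br-] | starting material
6 | lithium ester enolate of the Michael adduct (C10 quaternary, methyl cis to silicon; C9 unassigned) | CC1(C)CC[C@@H]([Si](C)(C)c2ccccc2)[C@](C)(C(C(=O)OC(C)(C)C)C=C(OC(C)(C)C)O[Li])C1=O | intermediate
7 | phosphorus ylide (C6 ylide carbon on the C8 side chain; C8/C9 unassigned) | CC1(C)CC[C@@H]([Si](C)(C)c2ccccc2)[C@](C)(C(C(=O)OC(C)(C)C)C(CC=P(c3ccccc3)(c4ccccc4)c5ccccc5)C(=O)OC(C)(C)C)C1=O | intermediate
8 | di-tert-butyl 1β-[dimethyl(phenyl)silyl]drim-5-ene-11,12-dioate (C8/C9 epimers) | CC1(C)CC[C@@H]([Si](C)(C)c2ccccc2)[C@]2(C)C(C(=O)OC(C)(C)C)C(C(=O)OC(C)(C)C)CC=C12 | intermediate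
9 | di-tert-butyl 1β-[dimethyl(phenyl)silyl]-5α-drimane-11,12-dioate (C8/C9 epimers) | CC1(C)CC[C@@H]([Si](C)(C)c2ccccc2)[C@]2(C)C(C(=O)OC(C)(C)C)C(C(=O)OC(C)(C)C)CC[C@@H]12 | intermediate
10 | di-tert-butyl 1β-[dimethyl(phenyl)silyl]-8-(phenylselanyl)-5α-drimane-11,12-dioate | CC1(C)CC[C@@H]([Si](C)(C)c2ccccc2)[C@]2(C)C(C(=O)OC(C)(C)C)C([Se]c3ccccc3)(C(=O)OC(C)(C)C)CC[C@@H]12 | intermediate
11 | di-tert-butyl 1β-[dimethyl(phenyl)silyl]drim-7-ene-11,12-dioate (C9 epimers) | CC1(C)CC[C@@H]([Si](C)(C)c2ccccc2)[C@]2(C)C(C(=O)OC(C)(C)C)C(C(=O)OC(C)(C)C)=CC[C@@H]12 | intermediate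
12 | di-tert-butyl 1β-hydroxydrim-7-ene-11,12-dioate (C9 epimers) | CC1(C)CC[C@@H](O)[C@]2(C)C(C(=O)OC(C)(C)C)C(C(=O)OC(C)(C)C)=CC[C@@H]12 | intermediate
13 | dilithium alkoxide dienolate (C9=C11 enolate, Δ7) | CC1(C)CC[C@@H](O[Li])[C@]2(C)C(=C(OC(C)(C)C)O[Li])C(C(=O)OC(C)(C)C)=CC[C@@H]12 | intermediate
14 | di-tert-butyl 1β-hydroxydrim-7-ene-11,12-dioate, 9α-H (C11 β) | CC1(C)CC[C@@H](O)[C@]2(C)[C@@H](C(=O)OC(C)(C)C)C(C(=O)OC(C)(C)C)=CC[C@@H]12 | intermediate
15 | drim-7-ene-1β,11,12-triol | CC1(C)CC[C@@H](O)[C@]2(C)[C@@H](CO)C(CO)=CC[C@@H]12 | intermediate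
16 | 11,12-bis(triethylsilyloxy)drim-7-en-1β-ol | CC1(C)CC[C@@H](O)[C@]2(C)[C@@H](CO[Si](CC)(CC)CC)C(CO[Si](CC)(CC)CC)=CC[C@@H]12 | intermediate
17 | (E)-p-coumaric acid | OC(=O)/C=C/c1ccc(O)cc1 | starting material
18 | tert-butyldimethylsilyl (E)-3-[4-(tert-butyldimethylsilyloxy)phenyl]prop-2-enoate | CC(C)(C)[Si](C)(C)OC(=O)/C=C/c1ccc(O[Si](C)(C)C(C)(C)C)cc1 | intermediate
19 | (E)-3-[4-(tert-butyldimethylsilyloxy)phenyl]prop-2-enoic acid | OC(=O)/C=C/c1ccc(O[Si](C)(C)C(C)(C)C)cc1 | intermediate
20 | mixed anhydride of 19 with 2,4,6-trichlorobenzoic acid | O=C(/C=C/c1ccc(O[Si](C)(C)C(C)(C)C)cc1)OC(=O)c1c(Cl)cc(Cl)cc1Cl | intermediate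
21 | 11,12-bis(triethylsilyloxy)drim-7-en-1β-yl (E)-3-[4-(tert-butyldimethylsilyloxy)phenyl]prop-2-enoate | CC1(C)CC[C@@H](OC(=O)/C=C/c3ccc(O[Si](C)(C)C(C)(C)C)cc3)[C@]2(C)[C@@H](CO[Si](CC)(CC)CC)C(CO[Si](CC)(CC)CC)=CC[C@@H]12 | intermediate
22 | 11,12-dihydroxydrim-7-en-1β-yl (E)-3-[4-(tert-butyldimethylsilyloxy)phenyl]prop-2-enoate | CC1(C)CC[C@@H](OC(=O)/C=C/c3ccc(O[Si](C)(C)C(C)(C)C)cc3)[C@]2(C)[C@@H](CO)C(CO)=CC[C@@H]12 | intermediate
23 | 1β-[(E)-4-(tert-butyldimethylsilyloxy)cinnamoyloxy]drim-7-ene-11,12-dial | CC1(C)CC[C@@H](OC(=O)/C=C/c3ccc(O[Si](C)(C)C(C)(C)C)cc3)[C@]2(C)[C@@H](C=O)C(C=O)=CC[C@@H]12 | intermediate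
24 | 1β-(E)-p-coumaroyloxypolygodial (CNP0187624.1) | CC1(C)CC[C@@H](OC(=O)/C=C/c2ccc(O)cc2)[C@]2(C)[C@@H](C=O)C(C=O)=CC[C@@H]12 | target

**Step count and risks**

Total step count: 14. Longest linear sequence: 13 steps (1 → 2 → 3 → 8 → 9 → 11 → 12 → 14 → 15 → 16 → 21 → 22 → 23 → 24).

Steps most likely to fail:

- **Step 3.** The first Michael addition may be slow or reversible at the crowded C10, and the ylide may fail to add to the C5 carbonyl group, which lies between two quaternary carbons. The fallback closes the same bond by reductive coupling of two carbonyl carbons. It sets out from 3: the enolate is added to 4 as before, but the ester enolate is trapped with allyl bromide to give the C8-allyl keto diester F1. Ozonolysis (O3, CH2Cl2/MeOH, −78 °C; Me2S) cleaves the allyl group to the C6 keto aldehyde F2. An intramolecular McMurry coupling (TiCl3(DME)1.5, Zn–Cu couple, DME, reflux, slow addition) then joins C5 and C6 and comes back to the route at 8.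

- **Step 7.** The dienolate may be protonated at C7, which returns the conjugated Δ8 isomer, or from the β face, which gives the 9α ester. The fallback enforces C9 through a temporary lactone. It sets out from 12: catalytic KOt-Bu in THF should move the double bond into conjugation and close the 1β-alkoxide onto the C11 ester to give the Δ8 1,11-olide F3. Treatment with LDA and then AcOH at −78 °C deconjugates it to the Δ7 1,11-olide F4; the five-membered ring that bridges C1 and C9 can only be trans-fused to both six-membered rings, so C9–H must be α. LiAlH4 reduces lactone and ester together and comes back to the route at 15.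

- **Step 11.** Acylation of the neopentyl 1β-hydroxyl next to the C11 silyloxymethyl group may be slow, so that the mixed anhydride decomposes first. The fallback builds the cinnamate on the alcohol. It sets out from 16: the small acylating agent diethylphosphonoacetyl chloride (pyridine, DMAP, CH2Cl2) gives the phosphonoacetate F5. A Horner–Wadsworth–Emmons olefination with 4-(tert-butyldimethylsilyloxy)benzaldehyde (LiCl, DBU, MeCN) should then give the (E)-ester and comes back to the route at 21.

**Further compounds**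

F1 | step 3 | C8-allyl keto diester (3 bearing at C10 the CH(CO2tBu)–CH(CO2tBu)–CH2CH=CH2 chain, methyl cis to silicon; C8/C9 epimers) | CC1(C)CC[C@@H]([Si](C)(C)c2ccccc2)[C@](C)(C(C(=O)OC(C)(C)C)C(CC=C)C(=O)OC(C)(C)C)C1=O
F2 | step 3 | C6 keto aldehyde (allyl group of F1 cleaved to CH2CHO; C8/C9 epimers) | CC1(C)CC[C@@H]([Si](C)(C)c2ccccc2)[C@](C)(C(C(=O)OC(C)(C)C)C(CC=O)C(=O)OC(C)(C)C)C1=O
F3 | step 7 | tert-butyl 11-oxo-drim-8-ene-1β,11-olide-12-oate (Δ8 1,11-olide) | CC1(C)CC[C@@H](O3)[C@]2(C)C(C3=O)=C(C(=O)OC(C)(C)C)CC[C@@H]12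
F4 | step 7 | tert-butyl 11-oxo-drim-7-ene-1β,11-olide-12-oate (Δ7 1,11-olide, 9α-H) | CC1(C)CC[C@@H](O3)[C@]2(C)[C@@H](C3=O)C(C(=O)OC(C)(C)C)=CC[C@@H]12
F5 | step 11 | 11,12-bis(triethylsilyloxy)drim-7-en-1β-yl 2-(diethoxyphosphoryl)acetate | CC1(C)CC[C@@H](OC(=O)CP(=O)(OCC)OCC)[C@]2(C)[C@@H](CO[Si](CC)(CC)CC)C(CO[Si](CC)(CC)CC)=CC[C@@H]12
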